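**Assumption (one line):** the target SMILES has no stereocentre and no configurationally stable axis, so the molecule is achiral and there is no enantiomer to select; reagents that only donate atoms (MOMCl, prenyl bromide, etc.) are given by name and SMILES in each step and are not numbered.

## Retrosynthetic overview

1. Artopetelin C ⇐ its tris-MOM ether (global acetal cleavage is the last step).
2. Furan ring and the C7 quaternary carbon are made together, last: an o-alkynyl aryl prenyl ether undergoes [3,3] shift of the O-prenyl group to the only free ortho carbon (giving 1,1-dimethylallyl), and the freed phenoxide closes onto the alkyne (proposed "Claisen-relay annulation").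
3. The diarylalkyne ⇐ Sonogashira coupling of a hindered B-ring aryl triflate with an A-ring terminal alkyne.
4. B-ring triflate ⇐ phloroglucinol: chromanone annulation (pyran ring formed first), chelation-controlled 7-O-MOM, C4 deoxygenation, O-(1,1-dimethylallyl) ether then Claisen (6-prenyl), triflation of the 5-OH.
5. A-ring alkyne ⇐ 2,4,6-trihydroxybenzaldehyde: bis-MOM, O-prenylation of the chelated OH, Ohira–Bestmann. Ring order: pyran, then furan.

## Route

**Step 1**
Reactants: 1 phloroglucinol; 2 3,3-dimethylacrylic acid
Product: 3, 5,7-dihydroxy-2,2-dimethylchroman-4-one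
Conditions: MeSO3H, P2O5, 70 °C
Reagents that add atoms: 3,3-dimethylacrylic acid (reactant 2), CC(C)=CC(=O)O
Why: Friedel–Crafts acylation followed by intramolecular oxa-Michael closure gives the chromanone in one pot, and the C3 symmetry of 1 allows only one regioisomer.

**Step 2**
Reactants: 3
Product: 4, 5-hydroxy-7-(methoxymethoxy)-2,2-dimethylchroman-4-one
Conditions: MOMCl (1.1 equiv), i-Pr2NEt, CH2Cl2, 0 °C
Reagents that add atoms: chloromethyl methyl ether, COCCl
Why: the 5-OH is hydrogen-bonded to the C4 carbonyl, so only the 7-OH is alkylated (chelation-controlled MOM protection).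

**Step 3**
Reactants: 4
Product: 5, 7-(methoxymethoxy)-2,2-dimethylchroman-5-ol
Conditions: ClCO2Et, Et3N, THF, 0 °C; then NaBH4, H2O, 0 °C→rt
Reagents that add atoms: none
Why: carbonate-assisted borohydride deoxygenation of an o-hydroxyaryl ketone (carbonate transfer to the benzylic alkoxide, elimination to an o-quinone methide, 1,4-hydride reduction) turns C=O into CH2 under non-acidic conditions that keep the MOM group.

**Step 4**
Reactants: 5
Product: 6, 7-(methoxymethoxy)-2,2-dimethyl-5-[(2-methylbut-3-en-2-yl)oxy]chroman
Conditions: tert-butyl (2-methylbut-3-en-2-yl) carbonate, Pd(PPh3)4 (2 mol %), THF, 0 °C→rt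
Reagents that add atoms: tert-butyl (2-methylbut-3-en-2-yl) carbonate, C=CC(C)(C)OC(=O)OC(C)(C)C
Why: Tsuji–Trost O-allylation, in which the phenoxide attacks the π-prenyl-Pd at the more substituted terminus under kinetic control to give the tertiary (1,1-dimethylallyl) aryl ether.

**Step 5**
Reactants: 6
Product: 7, 7-(methoxymethoxy)-2,2-dimethyl-6-(3-methylbut-2-en-1-yl)chroman-5-ol
Conditions: PhMe, 120 °C (sealed tube)
Reagents that add atoms: none
Why: aromatic Claisen rearrangement ([3,3], allyl inversion) delivers a normal prenyl group to C6, the only ortho carbon bearing H (C4a is blocked).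

**Step 6**
Reactants: 7
Product: 8, 7-(methoxymethoxy)-2,2-dimethyl-6-(3-methylbut-2-en-1-yl)chroman-5-yl trifluoromethanesulfonate
Conditions: NaH, PhNTf2, THF, 0 °C→rt
Reagents that add atoms: N-phenyl-bis(trifluoromethanesulfonimide), O=S(=O)(N(c1ccccc1)S(=O)(=O)C(F)(F)F)C(F)(F)F
Why: O-sulfonylation of the sodium phenoxide with a neutral triflating agent avoids TfOH, which would cyclise the ortho-prenyl group or cleave the MOM group.

**Step 7**
Reactants: 9, 2,4,6-trihydroxybenzaldehyde
Product: 10, 2-hydroxy-4,6-bis(methoxymethoxy)benzaldehyde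
Conditions: MOMCl (2.2 equiv), i-Pr2NEt, CH2Cl2, 0 °C→rt
Reagents that add atoms: chloromethyl methyl ether, COCCl
Why: after the first ortho-OH and the para-OH are protected, the remaining ortho-OH is chelated to the aldehyde and stays free (chelation-controlled MOM protection).

**Step 8**
Reactants: 10
Product: 11, 2,4-bis(methoxymethoxy)-6-[(3-methylbut-2-en-1-yl)oxy]benzaldehyde
Conditions: prenyl bromide, K2CO3, DMF, rt
Reagents that add atoms: 1-bromo-3-methylbut-2-ene (prenyl bromide), CC(C)=CCBr
Why: Williamson O-alkylation (SN2 at the primary carbon) of the chelated phenoxide in a polar aprotic solvent gives the O-prenyl ether.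

**Step 9**
Reactants: 11
Product: 12, 2-ethynyl-1,5-bis(methoxymethoxy)-3-[(3-methylbut-2-en-1-yl)oxy]benzene
Conditions: dimethyl (1-diazo-2-oxopropyl)phosphonate, K2CO3, MeOH, rt
Reagents that add atoms: Ohira–Bestmann reagent (donates the terminal alkyne carbon), COP(=O)(OC)C(=[N+]=[N-])C(C)=O
Why: Seyferth–Gilbert homologation (Ohira–Bestmann variant) converts the aldehyde into the terminal alkyne under mild base that MOM and prenyl ethers tolerate.

**Step 10**
Reactants: 8; 12
Product: 13, 5-{[2,4-bis(methoxymethoxy)-6-(3-methylbut-2-en-1-yloxy)phenyl]ethynyl}-7-(methoxymethoxy)-2,2-dimethyl-6-(3-methylbut-2-en-1-yl)chroman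
Conditions: PdCl2(MeCN)2 (5 mol %), XPhos (12 mol %), Cs2CO3, MeCN, 80 °C
Reagents that add atoms: none
Why: copper-free Sonogashira coupling, where a bulky biaryl phosphine allows oxidative addition of the di-ortho-substituted triflate and the linear alkyne tolerates the congestion; the prenyl ether (trisubstituted alkene, no amine nucleophile present) should not be ionised by Pd(0).

**Step 11 (proposed new step)**
Reactants: 13
Product: 14, 2-[7-(methoxymethoxy)-2,2-dimethyl-6-(3-methylbut-2-en-1-yl)chroman-5-yl]-4,6-bis(methoxymethoxy)-7-(2-methylbut-3-en-2-yl)benzofuran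
Conditions: CsF (2 equiv), PhNEt2, 185 °C (sealed tube, degassed)
Reagents that add atoms: none
Why: Proposed new method: a "Claisen-relay annulation" in which the O-prenyl group that masked the phenol undergoes thermal [3,3] shift with allyl inversion to the only open ortho carbon (the other ortho carbon carries the alkyne), forming the C7–C(CH3)2CH=CH2 quaternary bond, and the caesium phenoxide so released adds 5-endo-dig to the neighbouring diarylalkyne before the ortho-(1,1-dimethylallyl)phenol can enter OH-dependent abnormal-Claisen or dihydrofuran pathways; because only this oxygen is unmasked, the furan closes with the correct regiochemistry (7- rather than 5-substituted); the closest known reaction types are the thermal aromatic Claisen rearrangement of aryl prenyl ethers, the CsF-mediated Claisen/cyclisation of aryl propargyl ethers to 2-methylbenzofurans, and base-mediated cycloisomerisation of o-alkynylphenols.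

**Step 12**
Reactants: 14
Product: 15, Artopetelin C, 2-[7-hydroxy-2,2-dimethyl-6-(3-methylbut-2-en-1-yl)chroman-5-yl]-7-(2-methylbut-3-en-2-yl)benzofuran-4,6-diol
Conditions: 3 M aq HCl/MeOH (1:5), 45 °C
Reagents that add atoms: none
Why: acid-catalysed acetal (MOM) hydrolysis at mild temperature is faster than protonation of the prenyl or 1,1-dimethylallyl alkenes, so the three phenols are released without chroman or dihydrofuran formation.

## Compound list

1 | phloroglucinol | Oc1cc(O)cc(O)c1 | starting material
2 | 3,3-dimethylacrylic acid | CC(C)=CC(=O)O | starting material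
3 | 5,7-dihydroxy-2,2-dimethylchroman-4-one | CC1(C)CC(=O)c2c(O)cc(O)cc2O1 | intermediate
4 | 5-hydroxy-7-(methoxymethoxy)-2,2-dimethylchroman-4-one | COCOc1cc(O)c2C(=O)CC(C)(C)Oc2c1 | intermediate
5 | 7-(methoxymethoxy)-2,2-dimethylchroman-5-ol | COCOc1cc(O)c2CCC(C)(C)Oc2c1 | intermediate
6 | 7-(methoxymethoxy)-2,2-dimethyl-5-[(2-methylbut-3-en-2-yl)oxy]chroman | COCOc1cc(OC(C)(C)C=C)c2CCC(C)(C)Oc2c1 | intermediate
7 | 7-(methoxymethoxy)-2,2-dimethyl-6-(3-methylbut-2-en-1-yl)chroman-5-ol | COCOc1cc2OC(C)(C)CCc2c(O)c1CC=C(C)C | intermediate
8 | 7-(methoxymethoxy)-2,2-dimethyl-6-(3-methylbut-2-en-1-yl)chroman-5-yl trifluoromethanesulfonate | COCOc1cc2OC(C)(C)CCc2c(OS(=O)(=O)C(F)(F)F)c1CC=C(C)C | intermediate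
9 | 2,4,6-trihydroxybenzaldehyde | O=Cc1c(O)cc(O)cc1O | starting material
10 | 2-hydroxy-4,6-bis(methoxymethoxy)benzaldehyde | COCOc1cc(O)c(C=O)c(OCOC)c1 | intermediate
11 | 2,4-bis(methoxymethoxy)-6-[(3-methylbut-2-en-1-yl)oxy]benzaldehyde | COCOc1cc(OCC=C(C)C)c(C=O)c(OCOC)c1 | intermediate
12 | 2-ethynyl-1,5-bis(methoxymethoxy)-3-[(3-methylbut-2-en-1-yl)oxy]benzene | C#Cc1c(OCOC)cc(OCOC)cc1OCC=C(C)C | intermediate
13 | 5-{[2,4-bis(methoxymethoxy)-6-(prenyloxy)phenyl]ethynyl}-7-(methoxymethoxy)-2,2-dimethyl-6-prenylchroman | COCOc1cc2OC(C)(C)CCc2c(C#Cc2c(OCOC)cc(OCOC)cc2OCC=C(C)C)c1CC=C(C)C | intermediate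
14 | 2-[7-(methoxymethoxy)-2,2-dimethyl-6-prenylchroman-5-yl]-4,6-bis(methoxymethoxy)-7-(2-methylbut-3-en-2-yl)benzofuran | C=CC(C)(C)c1c(OCOC)cc(OCOC)c2cc(-c3c(CC=C(C)C)c(OCOC)cc4OC(C)(C)CCc34)oc12 | intermediate
15 | Artopetelin C (achiral) | C=CC(C)(C)c1c(O)cc(O)c2cc(-c3c(CC=C(C)C)c(O)cc4c3CCC(C)(C)O4)oc12 | target

## Summary

**Total steps:** 12
**Longest linear sequence:** 9 (steps 1–6, then 10–12); the A-ring branch is steps 7–9.

**Three steps most likely to fail**

1. **Step 11 (proposed Claisen-relay annulation).** Risks are para-Claisen or loss of isoprene, and a slow shift into the carbon flanked by O and OMOM. Fallback with known chemistry: run the aromatic Claisen earlier on aldehyde 11 (thermal or Eu(fod)3-catalysed, giving the chelated 3-(1,1-dimethylallyl)salicylaldehyde). Then protect that phenol as a TBS ether, make the alkyne by Corey–Fuchs, couple with 8 by Sonogashira, and treat with TBAF, which removes TBS and closes the furan by fluoride-mediated 5-endo-dig cyclisation to give 14.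

2. **Step 10 (Sonogashira on a 2,6-disubstituted, electron-rich triflate).** Risks are slow oxidative addition, triflate hydrolysis, or Pd-mediated loss or transfer of the prenyl ether. Fallback: form the furan before the biaryl bond. Convert 12 into 4,6-bis(methoxymethoxy)-7-(2-methylbut-3-en-2-yl)benzofuran by stepwise thermal Claisen and Cu(I)- or base-mediated cyclisation of the terminal o-ethynylphenol. Then C2-lithiate (n-BuLi, −78 °C), transmetalate with ZnCl2, and join to 8 by Negishi coupling with a bulky NHC-Pd catalyst to reach 14 directly.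

3. **Step 12 (acidic removal of three MOM groups next to ortho-prenyl and ortho-1,1-dimethylallyl phenols).** Risk is acid-catalysed chroman or dihydrofuran formation. Fallback: change the protecting-group strategy to TBS ethers, installed on 3 and 9 in place of MOM. This variant uses Corey–Fuchs instead of Ohira–Bestmann, amine-base Sonogashira, and a neutral thermal Claisen followed by Au(I)-catalysed cyclisation. The final unveiling is then with buffered TBAF/AcOH, with no Brønsted acid.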